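| flask | solid substrate | reagent | remark | time |
|---|---|---|---|---|
| eta | 0.057 M | 0.021 M | run made earlier |  |
| gamma | 0.090 M | 0.021 M | run made earlier |  |
| epsilon | 0.041 M | 0.042 M | run made earlier |  |
| flask | 0.041 M | 0.0210 M |  | 15 min |

| run | time / min | mono adduct / % | solid substrate / % |
|---|---|---|---|
| eta | 2.00 | 14.3 | 21.6 |
| eta | 4.00 | 16.7 | 13.4 |
| eta | 6.00 | 17.4 | 12.0 |
| eta | 8.00 | 17.6 | 12.1 |
| eta | 10.0 | 17.5 | 11.4 |
| eta | 12.0 | 17.9 | 11.1 |
| gamma | 1.00 | 6.4 | 59.7 |
| gamma | 1.50 | 8.2 | 53.5 |
| gamma | 2.50 | 9.7 | 48.4 |
| gamma | 4.00 | 11.7 | 45.8 |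
| gamma | 8.00 | 11.1 | 44.3 |
| gamma | 12.0 | 11.0 | 44.4 |
| epsilon | 2.50 | 33.4 | 0 |
| epsilon | 5.00 | 36.5 | 0 |
| epsilon | 8.00 | 37.3 | 0 |
| epsilon | 10.0 | 35.9 | 0 |
| epsilon | 12.0 | 37.3 | 0.3 |

(readings scatter by 0.5 percentage points)
- given per volume of solution although it is solid: solid substrate
- the numbers in the tables scatter with a standard deviation of 0.5 percentage points
- at the start none of the solid substrate is in solution
- equivalents of reagent to solid substrate, everything else as given, that leave most mono adduct at 15 min
- the amount of mono adduct then, in percent of the solid substrate charged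
- the amount of mono adduct with the amounts as given

1. A one-step world turns each reagent into one mono adduct, so look at what the reagent really yields. Eta and gamma share 0.021 M of reagent, yet their last readings give 0.486 and 0.471 c(mono adduct) per c(reagent) charged, although gamma holds 1.58 times eta's solid substrate.

2. Time: between 8.00 min and 12.0 min, eta's mono adduct moves 0.3 percentage points, and the scatter is 0.5 points. So an error in the time barely matters.

3. Charges: from gamma to eta, with c(reagent) held, the last reading of mono adduct in percent rises 1.63 times as c(solid substrate) falls 1.58 times, so c(solid substrate) must be known well. Epsilon, with 2.00 times eta's reagent and less solid substrate, reads 37.3% at its last reading, against 17.9% in eta; two settings differ there, so c(reagent) is worth knowing well too, though these runs do not separate its effect.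

4. Freeze the reagent yield, mono adduct formed per reagent charged, 0.479. My reckoning for the flask, at 0.512 equiv, is 24.5%. Epsilon, at 1.02 equiv, yields 0.364, less than that, so the frozen yield cannot locate the optimum.

5. The forecast says 26%, above my figure, and 38% at 1.1 equiv, noting that “the yield curve is flattening”.

6. The flask gives 24.4%, and at best 38.3% at 1.21 equiv.

    starting material + reagent → mono adduct + by-product (k = 0.800 /M/s)
    reagent ⇌ dormant form (K = 1.30, k = 0.0290 /s)
    starting material + reagent → other mono adduct + by-product (k = 0.550 /M/s)
    reagent + mono adduct → bis adduct + by-product (k = 0.280 /M/s)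
    solid substrate ⇌ starting material, rate k5*(cs5 - [starting material]) while solid is left; crystals form when [starting material] > cs5 (solubility = 32.0 mM, k = 0.0410 /s)
    reagent + other mono adduct → bis adduct + by-product (k = 1.10 /M/s)

At 15.0 min the flask has 0% of its reagent left, so reagent is the limiting reagent, and its yield there is 0.477. Take a neighbour flask with 0.10 M of solid substrate: the carried yield predicts 10.1%, and that neighbour gives 10.2%.

The runs come from a simulation for substances that don't exist; scatter was added.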